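Ring B is cut at C1–C7 and C5–C6. What remains is a flat, fully substituted acylphloroglucinol: ring A (C1–C2–C3–C4–C5–C8) is that arene in its triketo form, and ring B adds just two carbons, C6 and C7, tied to the meta-related ring carbons C1 and C5. One palladium-catalysed dearomative annulation with a five-carbon bis-allylic electrophile (fast-ionising carbonate at one end, slower acetate at the other) should form both bonds, close ring B and set C1, C5 and C6 together. The precursor is the C-methyl, C-prenyl (R)-2-methylbutanoylphloroglucinol, two steps from 2-methylphloroglucinol. Chemoselective hydration of the isopropenyl group then gives the target.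

Key step: step 6

Atom numbering of the bicycle: C1 prenyl bridgehead, C2 and C4 ring carbonyl or enol carbons, C3 acyl-bearing carbon, C5 methyl bridgehead, C6 the CH, C7 the CH2, C8 bridging ketone.

Assumption: the sense of induction of the chiral ligand in step 6 cannot be derived with confidence; the route is written with the enantiomer that leads to the drawn series, which is to be identified from the first run.

Remark: enolised triketones are drawn in the tautomer of the target; the tautomers interconvert freely.

Design note: in the electrophile the tert-butyl carbonate sits on the CH2 next to the alkene CH and the acetate on the CH2 next to the methyl-bearing alkene carbon, so the end that ionises first is the end that must bond to C1. Two equal leaving groups could not be told apart. A tert-butyl rather than a methyl carbonate is chosen so that the alkoxide released cannot cleave the acetate. The arene is used with all three hydroxyls free.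

Step 1
Reactants: 1 2-methylbenzene-1,3,5-triol; 2 (R)-2-methylbutanoic acid
Product: 4 (2R)-2-methyl-1-(2,4,6-trihydroxy-3-methylphenyl)butan-1-one, via (R)-2-methylbutanoyl chloride 3 (not isolated)
Conditions: 2, (COCl)2, cat. DMF, CH2Cl2, 0 °C to rt, volatiles removed cold; then 1, AlCl3, PhNO2/CH2Cl2, 0 °C to rt; aq. HCl
Reagents that add atoms: none
Why: Friedel–Crafts acylation of the electron-rich triol at one of its two equivalent free ring positions should stop after one acylation because the ketone deactivates the ring, and without base and at low temperature no ketene or enol path is open, so the (R) centre of 2 should be retained.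

Step 2
Reactants: 4 (2R)-2-methyl-1-(2,4,6-trihydroxy-3-methylphenyl)butan-1-one; 5 1-bromo-3-methylbut-2-ene
Product: 6 (2R)-2-methyl-1-[2,4,6-trihydroxy-3-methyl-5-(3-methylbut-2-en-1-yl)phenyl]butan-1-one
Conditions: 5 (1.0 equiv), 1 M aq. KOH, 0 °C; then aq. HCl
Reagents that add atoms: none
Why: Base-mediated C-alkylation of the phenolate in water (hydrogen bonding masks the oxygens) should go to the only unsubstituted ring carbon, because substitution there ends in rearomatisation; one equivalent of bromide at 0 °C limits a second, dearomatising prenylation, and the acylphenolate does not enolise at the α-stereocentre.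

Step 3
Reactants: 7 3-methylbut-2-en-1-ol
Product: 8 tert-butyl 3-methylbut-2-en-1-yl carbonate
Conditions: Boc2O, Bu4NHSO4 (cat.), 30% aq. NaOH, CH2Cl2, 0 °C to rt
Reagents that add atoms: di-tert-butyl dicarbonate CC(C)(C)OC(=O)OC(=O)OC(C)(C)C
Why: Phase-transfer O-acylation of a primary allylic alcohol with Boc2O is a standard preparation of allylic tert-butyl carbonates, and nothing else in 7 reacts.

Step 4
Reactants: 8 tert-butyl 3-methylbut-2-en-1-yl carbonate
Product: 9 tert-butyl (2E)-4-hydroxy-3-methylbut-2-en-1-yl carbonate
Conditions: SeO2 (0.5 equiv), t-BuOOH (70% aq., 2 equiv), CH2Cl2, 0 °C to rt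
Reagents that add atoms: selenium dioxide O=[Se]=O (gives the hydroxyl oxygen; kept in turnover by tert-butyl hydroperoxide CC(C)(C)OO)
Why: Sharpless–Riley allylic oxidation (ene reaction, then [2,3]-sigmatropic shift) is known for prenyl esters to hydroxylate the methyl group trans to the chain and so should give the (E)-alcohol; the electron-poor CH2 next to the carbonate is left alone, and the run is stopped before much alcohol is carried on to the enal, which is removed here.

Step 5
Reactants: 9 tert-butyl (2E)-4-hydroxy-3-methylbut-2-en-1-yl carbonate
Product: 10 (2E)-4-acetoxy-3-methylbut-2-en-1-yl tert-butyl carbonate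
Conditions: Ac2O, pyridine, DMAP (cat.), CH2Cl2, 0 °C
Reagents that add atoms: acetic anhydride CC(=O)OC(C)=O
Why: Standard acetylation of a primary allylic alcohol, to which the carbonate and the alkene geometry are inert.

Step 6
Reactants: 6 (2R)-2-methyl-1-[2,4,6-trihydroxy-3-methyl-5-(3-methylbut-2-en-1-yl)phenyl]butan-1-one; 10 (2E)-4-acetoxy-3-methylbut-2-en-1-yl tert-butyl carbonate
Product: 12 (1R,5R,6S)-4-hydroxy-5-methyl-3-[(2R)-2-methylbutanoyl]-1-(3-methylbut-2-en-1-yl)-6-(prop-1-en-2-yl)bicyclo[3.2.1]oct-3-ene-2,8-dione, via C1-allylated dienone acetate 11 (not isolated)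
Conditions: 10 (1.2 equiv), Pd2(dba)3·CHCl3 (5 mol %), DACH-phenyl Trost ligand (12 mol %; the enantiomer that gives the drawn configuration at C1), degassed THF, rt, then 50 °C
Reagents that add atoms: none
Why: Zerovalent palladium ionises the allylic carbonate of 10 first (CO2 leaves and tert-butoxide deprotonates 6), the phenoxide attacks the unsubstituted CH2 terminus of this π-allyl through C1 to give dienone 11, and ionisation of the remaining allylic acetate gives a second π-allyl whose near CH terminus is taken by C5 of the enolate, which forms C5–C6, ends aromaticity for good and leaves the isopropenyl group on C6. The closest known chemistry is the palladium-catalysed dearomative conjunctive allylic annulation of acylphloroglucinols with 2-methylenepropane-1,3-diyl biscarbonates, joined here to the intramolecular Tsuji–Trost 5-exo alkylation that makes vinylcyclopentanes. Ring B (C1–C7–C6–C5–C8) closes by 5-exo attack of C5 on the π-allyl, preferred over 7-endo attack at the far CH2. C1 is set by the chiral ligand, which picks the face of the flat phenoxide (and can be corrected as long as 11 re-ionises), C5 follows from C1 because the two-carbon tether reaches only the face it sits on, and C6 is set in the closure, where the 2-methylallyl–palladium unit should turn away from the C2–C3–C4 enolate so that the isopropenyl group ends exo, on the side of C8. The step needs carbonate before acetate (carbonates ionise faster and irreversibly), C- over O-allylation and C1 before C5: O-allyl ethers and C-allyl dienones, the C3 adduct included, should return to the π-allyl under zerovalent palladium whereas the bridged trione does not, and of the two dienones the one allylated at C1 should close faster because it presents the less hindered methyl-bearing C5 to the internal allyl terminus.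

Step 7
Reactants: 12 (1R,5R,6S)-4-hydroxy-5-methyl-3-[(2R)-2-methylbutanoyl]-1-(3-methylbut-2-en-1-yl)-6-(prop-1-en-2-yl)bicyclo[3.2.1]oct-3-ene-2,8-dione
Product: 13 (1R,5R,6R)-4-hydroxy-6-(2-hydroxypropan-2-yl)-5-methyl-3-[(2R)-2-methylbutanoyl]-1-(3-methylbut-2-en-1-yl)bicyclo[3.2.1]oct-3-ene-2,8-dione
Conditions: Co(acac)2 (20 mol %), PhSiH3 (2.5 equiv), O2 (1 atm), THF, rt; then dilute aq. HCl
Reagents that add atoms: dioxygen O=O
Why: Mukaiyama hydration (cobalt hydride hydrogen atom transfer, capture of the tertiary radical by O2, reduction of the peroxide by silane) should give the Markovnikov tertiary alcohol at the 1,1-disubstituted isopropenyl group, which accepts the hydrogen atom faster than the trisubstituted prenyl alkene; no stereocentre is formed or touched, the ketones and the enol are inert to PhSiH3, and dilute acid in the work-up frees the triketone from cobalt.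

Compound list
1 | 2-methylbenzene-1,3,5-triol | Cc1c(O)cc(O)cc1O | starting material
2 | (R)-2-methylbutanoic acid | CC[C@@H](C)C(=O)O | starting material
3 | (R)-2-methylbutanoyl chloride | CC[C@@H](C)C(=O)Cl | intermediate
4 | (2R)-2-methyl-1-(2,4,6-trihydroxy-3-methylphenyl)butan-1-one | CC[C@@H](C)C(=O)c1c(O)cc(O)c(C)c1O | intermediate
5 | 1-bromo-3-methylbut-2-ene | CC(C)=CCBr | starting material
6 | (2R)-2-methyl-1-[2,4,6-trihydroxy-3-methyl-5-(3-methylbut-2-en-1-yl)phenyl]butan-1-one | CC[C@@H](C)C(=O)c1c(O)c(C)c(O)c(CC=C(C)C)c1O | intermediate
7 | 3-methylbut-2-en-1-ol | CC(C)=CCO | starting material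
8 | tert-butyl 3-methylbut-2-en-1-yl carbonate | CC(C)=CCOC(=O)OC(C)(C)C | intermediate
9 | tert-butyl (2E)-4-hydroxy-3-methylbut-2-en-1-yl carbonate | C/C(CO)=C\COC(=O)OC(C)(C)C | intermediate
10 | (2E)-4-acetoxy-3-methylbut-2-en-1-yl tert-butyl carbonate | C/C(COC(C)=O)=C\COC(=O)OC(C)(C)C | intermediate
11 | (2E)-4-[(1R)-2,4-dihydroxy-3-methyl-5-[(2R)-2-methylbutanoyl]-1-(3-methylbut-2-en-1-yl)-6-oxocyclohexa-2,4-dien-1-yl]-2-methylbut-2-en-1-yl acetate | CC[C@@H](C)C(=O)C1=C(O)C(C)=C(O)[C@@](CC=C(C)C)(C/C=C(\C)COC(C)=O)C1=O | intermediate
12 | (1R,5R,6S)-4-hydroxy-5-methyl-3-[(2R)-2-methylbutanoyl]-1-(3-methylbut-2-en-1-yl)-6-(prop-1-en-2-yl)bicyclo[3.2.1]oct-3-ene-2,8-dione | CC[C@@H](C)C(=O)C1=C(O)[C@]2(C)C(=O)[C@@](CC=C(C)C)(C[C@H]2C(C)=C)C1=O | intermediate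
13 | (1R,5R,6R)-4-hydroxy-6-(2-hydroxypropan-2-yl)-5-methyl-3-[(2R)-2-methylbutanoyl]-1-(3-methylbut-2-en-1-yl)bicyclo[3.2.1]oct-3-ene-2,8-dione | CC[C@@H](C)C(=O)C1=C(O)[C@]2(C)C(=O)[C@@](CC=C(C)C)(C[C@H]2C(C)(C)O)C1=O | target

Total step count: 7
Longest linear sequence: 5 steps (7 → 8 → 9 → 10 → 12 → 13; the arene branch 1 → 4 → 6 joins at step 6)

Steps most likely to fail

1. Step 6. The first allylation may lose site control (C5 instead of C1, which would place the bridge the other way round). The second π-allyl may be closed by an enol oxygen to a dihydrofuran that does not reopen fast enough. Facial selectivity at C1 or exo selectivity at C6 may be poor. The fallback sets out from 6 and 9 and comes back to the route at 12. It splits the annulation into two isolated operations with a hydroxyl as a dormant second leaving group. Tsuji–Trost allylation of 6 with hydroxy carbonate 9 under the catalyst of step 6 at room temperature should stop at (6R)-3,5-dihydroxy-6-[(2E)-4-hydroxy-3-methylbut-2-en-1-yl]-4-methyl-2-[(2R)-2-methylbutanoyl]-6-(3-methylbut-2-en-1-yl)cyclohexa-2,4-dien-1-one F1, because a free allylic hydroxyl does not ionise under these conditions. F1 is freed by chromatography from its site isomer and its C1 epimer. It is then closed to 12 by a dehydrative intramolecular Tsuji–Trost alkylation (Pd(PPh3)4, catalytic PhCO2H, toluene, 80 °C), a known way to use allylic alcohols with acidic carbon pronucleophiles, in which the acidic enol activates the hydroxyl.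

2. Step 7. Hydrogen atom transfer may also reach the prenyl alkene, or the reaction may stall because the acidic triketone binds the cobalt. The fallback sets out from 12 and comes back at 13 and replaces the radical hydration by an ionic one. Oxymercuration with Hg(OAc)2 in THF/H2O at 0 °C, which is known to be considerably faster for 1,1-disubstituted than for trisubstituted alkenes, should give (1R,5R,6R)-6-[1-(acetoxymercurio)-2-hydroxypropan-2-yl]-4-hydroxy-5-methyl-3-[(2R)-2-methylbutanoyl]-1-(3-methylbut-2-en-1-yl)bicyclo[3.2.1]oct-3-ene-2,8-dione F2 (either configuration at the new carbinol carbon, which becomes achiral again). Brief demercuration with NaBH4 in aq. NaOH at 0 °C, with the triketone held as its sodium enolate and the hindered C8 ketone reacting more slowly than the carbon–mercury bond, should then give 13.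

3. Step 2. A second, dearomatising prenylation and O-alkylation with chroman formation may consume the material. The fallback sets out from 4 and 8 and comes back at 6. It replaces the alkylation with bromide by a Tsuji–Trost prenylation with carbonate 8 (Pd(PPh3)4, THF, rt). O-prenyl ethers re-ionise under zerovalent palladium, attack occurs at the unsubstituted terminus of the prenyl π-allyl, and C-prenylation at the free ring carbon is made irreversible by rearomatisation. It makes no compound outside the route (F0).

Further compounds
F1 | step 6 | (6R)-3,5-dihydroxy-6-[(2E)-4-hydroxy-3-methylbut-2-en-1-yl]-4-methyl-2-[(2R)-2-methylbutanoyl]-6-(3-methylbut-2-en-1-yl)cyclohexa-2,4-dien-1-one | CC[C@@H](C)C(=O)C1=C(O)C(C)=C(O)[C@@](CC=C(C)C)(C/C=C(\C)CO)C1=O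
F2 | step 7 | (1R,5R,6R)-6-[1-(acetoxymercurio)-2-hydroxypropan-2-yl]-4-hydroxy-5-methyl-3-[(2R)-2-methylbutanoyl]-1-(3-methylbut-2-en-1-yl)bicyclo[3.2.1]oct-3-ene-2,8-dione | CC[C@@H](C)C(=O)C1=C(O)[C@]2(C)C(=O)[C@@](CC=C(C)C)(C[C@H]2C(C)(O)C[Hg]OC(C)=O)C1=O
F0 | step 2 | none | none
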